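**Retrosynthetic overview**
- Target 21 ⇒ 20 (C2 as dioxolane) ⇒ 17: both tiglates lead back to a C8-oxygenated C9 ketone; C9–O comes from hydride delivered on the β-face, C8–O from SN2 inversion of an 8β-bromide.
- 17 ⇒ 14 ⇒ 13: the C7 isopropenyl group, the C8=C9 enol ether and the β-hydrogen on C10 all arise from one thermal homodienyl [1,5]-H shift of a C9=C10 silyl enol ether flanked by a gem-dimethylcyclopropane (C7–C8–C11).
- Key disconnection C4–C5: ring A (C1–C2–C3–C4–C5–C10) is the last ring closed, by HAT-initiated radical 6-endo cyclisation of a 2-oxopent-4-enyl chain on C10 onto C5 (9 ⇒ 10), which sets C5 and C4.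
- Enabling feature: ring B carries oxygen at C9 next to ring-fusion carbon C10, so C9=O/C10=C5 is an enone whose β-carbon is the quaternary C5. Ring B with its C5 methyl and C7 isopropenyl is an m-menthane, i.e. all ten carbons of (+)-3-carene, whose cyclopropane shields the β-face.
- Ring order: ring B (carene six-ring, bought) → ring A (step 7) → cyclopropane opened (step 10); the C10 chain is built by α-iodination, Stille allylation, cleavage and allylboration.

Key step: step 7

Remark: eremophilane numbering is used (ring A = C1–C2–C3–C4–C5–C10, ketone at C2; ring B = C5–C6–C7–C8–C9–C10; C11–C13 = isopropenyl on C7; β = face of the C4 and C5 methyl groups); 10 and 11 are drawn as the 10β-H epimer, and a 10α-H epimer would converge at 13 because step 9 removes this centre and step 10 sets it.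

Step 1
Reactants: 1 (+)-3-carene
Product: 2 3-caren-5-one, (1R,6S)-4,7,7-trimethylbicyclo[4.1.0]hept-3-en-2-one
Conditions: CrO3 (cat.), t-BuOOH (70% aq.), CH2Cl2, rt
Reagents that add atoms: tert-butyl hydroperoxide, CC(C)(C)OO
Why: Chromium-catalysed allylic oxidation takes the ring CH2 next to the unsubstituted alkene carbon (the 1-methylcyclohexene → 3-methylcyclohexenone pattern) and should give the cyclopropyl enone with both carene stereocenters untouched; no new stereocenter.

Step 2
Reactants: 2 3-caren-5-one
Product: 3 4-iodo-3-caren-5-one, (1R,6S)-3-iodo-4,7,7-trimethylbicyclo[4.1.0]hept-3-en-2-one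
Conditions: I2, pyridine, CH2Cl2, 0 °C → rt
Reagents that add atoms: iodine, II
Why: Pyridine-mediated α-iodination of an enone (Baylis–Hillman-type addition, iodination, elimination) functionalises C10 without ever forming a γ-dienolate, which in this skeleton would be a norcaradiene and open to a cycloheptatrienolate; no new stereocenter.

Step 3
Reactants: 3 4-iodo-3-caren-5-one; 4 allyltributylstannane
Product: 5 4-allyl-3-caren-5-one, (1R,6S)-3-allyl-4,7,7-trimethylbicyclo[4.1.0]hept-3-en-2-one
Conditions: Pd2(dba)3 (cat.), AsPh3, CuI, NMP, 50 °C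
Reagents that add atoms: allyltributylstannane (4), C=CC[Sn](CCCC)(CCCC)CCCC
Why: Stille coupling of an α-iodoenone with an allylstannane is a standard neutral sp2–sp3 coupling and places the C1 carbon on C10; no new stereocenter.

Step 4
Reactants: 5 4-allyl-3-caren-5-one
Product: 6 2-[(1R,6S)-4,7,7-trimethyl-2-oxobicyclo[4.1.0]hept-3-en-3-yl]acetaldehyde
Conditions: OsO4 (cat.), NaIO4, 2,6-lutidine, dioxane/H2O, rt
Reagents that add atoms: sodium periodate (oxygen delivered through catalytic OsO4), [Na+].[O-]I(=O)(=O)=O
Why: Lemieux–Johnson cleavage; OsO4 should dihydroxylate only the terminal alkene and not the tetrasubstituted, electron-poor enone or the cyclopropane; no new stereocenter.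

Step 5
Reactants: 6 aldehyde; 7 allylboronic acid pinacol ester
Product: 8 (1R,6S)-3-(2-hydroxypent-4-en-1-yl)-4,7,7-trimethylbicyclo[4.1.0]hept-3-en-2-one (both carbinol epimers)
Conditions: CH2Cl2, rt; aqueous work-up
Reagents that add atoms: allylboronic acid pinacol ester (7), C=CCB1OC(C)(C)C(C)(C)O1
Why: Uncatalysed allylboration through a six-membered transition state adds to the aldehyde and not to the hindered conjugated ketone; the carbinol centre forms unselectively and is removed in step 6.

Step 6
Reactants: 8 homoallylic alcohol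
Product: 9 (1R,6S)-4,7,7-trimethyl-3-(2-oxopent-4-en-1-yl)bicyclo[4.1.0]hept-3-en-2-one
Conditions: Dess–Martin periodinane, pyridine, CH2Cl2, 0 °C → rt
Reagents that add atoms: none
Why: Dess–Martin oxidation under buffered conditions should give the β,γ-unsaturated ketone without moving the terminal alkene into conjugation; both epimers of 8 converge and no stereocenter is formed.

Step 7
Reactants: 9 allyl ketone
Product: 10 8,11-cycloeremophilane-2,9-dione (4β,5β-dimethyl; cyclopropane C7–C8–C11 on the β-face; 10β-H drawn)
Conditions: Fe(acac)3 (30 mol%), PhSiH3, EtOH/(CH2OH)2 5:1, 60 °C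
Reagents that add atoms: none
Why: An iron hydride formed from Fe(acac)3 and PhSiH3 transfers a hydrogen atom to the terminal carbon of the side-chain alkene, the secondary C4 radical adds to the enone β-carbon C5, and the C10 α-keto radical is reduced to the enolate and protonated by ethanol. The closest known reaction type is the iron-mediated reductive olefin coupling, i.e. a HAT-initiated intramolecular Giese addition of an alkene-tethered enone. Ring A (C1–C2–C3–C4–C5–C10) closes in the 6-endo-trig mode, because the tether leaves from the α-carbon C10 and the nucleophilic alkyl radical attacks the electrophilic β-terminus C5, whereas 5-exo attack at C10 would be polarity-mismatched and give a spiro ring. At C5 the radical should enter anti to the gem-dimethylcyclopropane, whose endo methyl covers the β-face, so the C5 methyl ends β, cis to the later isopropenyl group. At C4 the chair-like transition state has the C5 methyl axial and should place the C4 methyl outward (equatorial), away from the C9/C10 edge of ring B, which gives the cis-4,5-dimethyl pattern; C10 is not fixed here. The step needs HAT only at the side-chain alkene and an intact cyclopropane: the isopropenyl group is still masked as the cyclopropane, the enone is a poor HAT acceptor, and the C10 radical and enolate carry no spin on C9, so no cyclopropylcarbinyl opening is expected.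

Step 8
Reactants: 10 tricyclic diketone
Product: 11 2,2-ethylenedioxy-8,11-cycloeremophilan-9-one
Conditions: TMSOCH2CH2OTMS, TMSOTf (cat.), CH2Cl2, −78 °C
Reagents that add atoms: 1,2-bis(trimethylsilyloxy)ethane, C[Si](C)(C)OCCO[Si](C)(C)C
Why: Noyori ketalisation should take the unhindered C2 cyclohexanone and leave the C9 carbonyl, which is conjugated to the cyclopropane and flanked by the branched C8 and C10; no new stereocenter.

Step 9
Reactants: 11 ketal ketone
Product: 13 9-(tert-butyldimethylsilyloxy)-2,2-ethylenedioxy-8,11-cycloeremophil-9(10)-ene, via potassium enolate 12 (not isolated)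
Conditions: KHMDS, THF, −78 → 0 °C; TBSCl, −78 °C → rt
Reagents that add atoms: tert-butyldimethylsilyl chloride, CC(C)(C)[Si](C)(C)Cl
Why: C10–H is the only enolisable α-hydrogen of the C9 ketone (C8–H is a cyclopropane C–H), so enolate formation and O-silylation are regiospecific and erase the C10 centre of either epimer.

Step 10
Reactants: 13 silyl enol ether
Product: 14 9-(tert-butyldimethylsilyloxy)-2,2-ethylenedioxy-10βH-eremophila-8,11-diene
Conditions: toluene, sealed tube (silylated glass, trace Et3N), 210 °C
Reagents that add atoms: none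
Why: Thermal homodienyl [1,5]-hydrogen shift (retro-ene) of a cis-methyl vinylcyclopropane, the reaction that converts 2-carene into trans-isolimonene: the endo methyl on C11 passes H to C10 across the β-face, C8–C11 breaks, the isopropenyl group appears on C7 with retention and the enol ether moves to C8=C9, so the new C10 centre (H β, cis ring fusion) is set by suprafacial intramolecular delivery from the cyclopropane face.

Step 11
Reactants: 14 silyl enol ether
Product: 15 8β-bromo-2,2-ethylenedioxy-10βH-eremophil-11-en-9-one
Conditions: NBS, NaHCO3, THF, −78 °C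
Reagents that add atoms: N-bromosuccinimide, O=C1CCC(=O)N1Br
Why: Electrophilic bromination of a silyl enol ether, much faster than attack on the isopropenyl group; bromine should enter C8 axially on the convex β-face (the α-face is covered by the axial C5–C4 bond of ring A), giving the axial 8β-bromide, which is also the favoured α-bromo ketone epimer.

Step 12
Reactants: 15 bromo ketone; 16 tiglic acid
Product: 17 8α-tigloyloxy-2,2-ethylenedioxy-10βH-eremophil-11-en-9-one
Conditions: tiglic acid, Cs2CO3, DMF, 0 °C → rt
Reagents that add atoms: tiglic acid (16), C/C=C(\C)C(=O)O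
Why: SN2 displacement of an axial α-keto bromide by a carboxylate, accelerated by the adjacent carbonyl; inversion at C8 gives the equatorial 8α-ester trans to the C7 isopropenyl group, which is also the more stable epimer.

Step 13
Reactants: 17 tigloyloxy ketone; 18 tigloyl chloride
Product: 20 8α,9α-bis(tigloyloxy)-2,2-ethylenedioxy-10βH-eremophil-11-ene, via lithium alkoxide 19 (not isolated)
Conditions: L-Selectride (1.05 equiv), THF, −78 °C; then tigloyl chloride, DMAP (cat.), −78 °C → rt
Reagents that add atoms: tigloyl chloride (18), C/C=C(\C)C(=O)Cl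
Why: Bulky-hydride reduction with in-situ O-acylation of the alkoxide; axial attack on C9 from the α-face is blocked by the syn-axial C5–C4 bond, so hydride should arrive from the β-side and give the axial 9α-alkoxide cis to the 8α-ester, and any 1,2-acyl shift between O8 and O9 is harmless because both oxygens end as tiglates.

Step 14
Reactants: 20 bis-tiglate ketal
Product: 21 8α,9α-bis(tigloyloxy)-10βH-eremophil-11-en-2-one (target)
Conditions: 1 M HCl, THF, rt
Reagents that add atoms: water, O
Why: Acid-catalysed hydrolysis of the dioxolane; the tiglates, the isopropenyl group and the ring fusion (no longer α to a carbonyl) should survive dilute acid, and no stereocenter is touched.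

**Compound list**
1 | (+)-3-carene, (1S,6R)-3,7,7-trimethylbicyclo[4.1.0]hept-3-ene | CC1=CC[C@@H]2[C@H](C1)C2(C)C | starting material
2 | 3-caren-5-one, (1R,6S)-4,7,7-trimethylbicyclo[4.1.0]hept-3-en-2-one | CC1=CC(=O)[C@@H]2[C@H](C1)C2(C)C | intermediate
3 | 4-iodo-3-caren-5-one, (1R,6S)-3-iodo-4,7,7-trimethylbicyclo[4.1.0]hept-3-en-2-one | CC1(C)[C@H]2CC(C)=C(I)C(=O)[C@@H]12 | intermediate
4 | allyltributylstannane | C=CC[Sn](CCCC)(CCCC)CCCC | starting material
5 | 4-allyl-3-caren-5-one, (1R,6S)-3-allyl-4,7,7-trimethylbicyclo[4.1.0]hept-3-en-2-one | CC1(C)[C@H]2CC(C)=C(CC=C)C(=O)[C@@H]12 | intermediate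
6 | 2-[(1R,6S)-4,7,7-trimethyl-2-oxobicyclo[4.1.0]hept-3-en-3-yl]acetaldehyde | CC1(C)[C@H]2CC(C)=C(CC=O)C(=O)[C@@H]12 | intermediate
7 | allylboronic acid pinacol ester | C=CCB1OC(C)(C)C(C)(C)O1 | starting material
8 | (1R,6S)-3-(2-hydroxypent-4-en-1-yl)-4,7,7-trimethylbicyclo[4.1.0]hept-3-en-2-one, both carbinol epimers | CC1(C)[C@H]2CC(C)=C(CC(O)CC=C)C(=O)[C@@H]12 | intermediate
9 | (1R,6S)-4,7,7-trimethyl-3-(2-oxopent-4-en-1-yl)bicyclo[4.1.0]hept-3-en-2-one | CC1(C)[C@H]2CC(C)=C(CC(=O)CC=C)C(=O)[C@@H]12 | intermediate
10 | 8,11-cycloeremophilane-2,9-dione (4β,5β-dimethyl, β-cyclopropane, 10β-H) | CC1(C)[C@H]2C[C@@]3(C)[C@H](CC(=O)C[C@@H]3C)C(=O)[C@@H]12 | intermediate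
11 | 2,2-ethylenedioxy-8,11-cycloeremophilan-9-one | CC1(C)[C@H]2C[C@@]3(C)[C@H](CC4(OCCO4)C[C@@H]3C)C(=O)[C@@H]12 | intermediate
12 | potassium enolate of 11 (C9–O, C9=C10) | CC1(C)[C@H]2C[C@@]3(C)C(CC4(OCCO4)C[C@@H]3C)=C([O-])[C@@H]12.[K+] | intermediate
13 | 9-(tert-butyldimethylsilyloxy)-2,2-ethylenedioxy-8,11-cycloeremophil-9(10)-ene | CC1(C)[C@H]2C[C@@]3(C)C(CC4(OCCO4)C[C@@H]3C)=C(O[Si](C)(C)C(C)(C)C)[C@@H]12 | intermediate
14 | 9-(tert-butyldimethylsilyloxy)-2,2-ethylenedioxy-10βH-eremophila-8,11-diene | C=C(C)[C@H]1C[C@@]2(C)[C@H](CC3(OCCO3)C[C@@H]2C)C(O[Si](C)(C)C(C)(C)C)=C1 | intermediate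
15 | 8β-bromo-2,2-ethylenedioxy-10βH-eremophil-11-en-9-one | C=C(C)[C@H]1C[C@@]2(C)[C@H](CC3(OCCO3)C[C@@H]2C)C(=O)[C@H]1Br | intermediate
16 | tiglic acid, (E)-2-methylbut-2-enoic acid | C/C=C(\C)C(=O)O | starting material
17 | 8α-tigloyloxy-2,2-ethylenedioxy-10βH-eremophil-11-en-9-one | C=C(C)[C@H]1C[C@@]2(C)[C@H](CC3(OCCO3)C[C@@H]2C)C(=O)[C@@H]1OC(=O)/C(C)=C/C | intermediate
18 | tigloyl chloride, (E)-2-methylbut-2-enoyl chloride | C/C=C(\C)C(=O)Cl | starting material
19 | lithium 9α-alkoxide of the 8α-tigloyloxy ketal | C=C(C)[C@H]1C[C@@]2(C)[C@H](CC3(OCCO3)C[C@@H]2C)[C@H]([O-])[C@@H]1OC(=O)/C(C)=C/C.[Li+] | intermediate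
20 | 8α,9α-bis(tigloyloxy)-2,2-ethylenedioxy-10βH-eremophil-11-ene | C=C(C)[C@H]1C[C@@]2(C)[C@H](CC3(OCCO3)C[C@@H]2C)[C@H](OC(=O)/C(C)=C/C)[C@@H]1OC(=O)/C(C)=C/C | intermediate
21 | 8α,9α-bis(tigloyloxy)-10βH-eremophil-11-en-2-one | C=C(C)[C@H]1C[C@@]2(C)[C@H](CC(=O)C[C@@H]2C)[C@H](OC(=O)/C(C)=C/C)[C@@H]1OC(=O)/C(C)=C/C | target

**Step count and risks**
Total step count: 14. Longest linear sequence: 14 steps (1 → 21).

Steps most likely to fail:

1. Step 7. The C4 radical may be reduced before it closes onto the fully substituted C5, or it may close with poor control of the C4 configuration. The fallback sets out from aldehyde 6 and replaces the alkyl radical by a vinyl radical, so that C4 is set afterwards by hydrogenation. Indium-mediated Barbier addition of 2,3-dibromopropene (THF/H2O) should give the bromo homoallylic alcohol F1, and Dess–Martin oxidation the vinyl bromide ketone F2. Slow addition of Bu3SnH/AIBN in benzene at 80 °C should generate the C4 vinyl radical, which closes 6-endo onto C5 anti to the cyclopropane to give the 4-methylene diketone F3. Hydrogenation over RhCl(PPh3)3 from the face opposite the axial C5 methyl should then give the cis-4,5-dimethyl compound and return to the route at 10.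

2. Step 10. The [1,5]-hydrogen shift may need temperatures at which desilylation of the enol ether or loss of the ketal competes. The fallback sets out from diketone 10 and opens the ring ionically. HBr in acetic acid at 0 °C should cleave the protonated cyclopropyl ketone at the tertiary carbon to give the bromo diketone F4, with C10 settling in the cis-fused form. Sodium acetate in hot acetic acid should eliminate HBr to the isopropenyl diketone F5; some isopropylidene isomer would have to be separated, and strong base must be avoided because it would re-close the cyclopropane. Noyori ketalisation of C2 should give the ketal ketone F6, and kinetic enolisation at the C8 methylene (LDA, TBSCl, THF, −78 °C) returns to the route at 14.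

3. Step 12. E2 loss of HBr across C7–C8 (axial bromide anti to the axial C7–H) or slow substitution on the concave α-face may outrun the SN2 reaction. The fallback sets out from silyl enol ether 14 and brings in the oxygen first. Rubottom oxidation (dimethyldioxirane, acetone, −78 °C; then aqueous citric acid) on the convex β-face should give the 8β-hydroxy ketone F7. Mitsunobu esterification with tiglic acid 16 (PPh3, DIAD, THF) should invert C8 and return to the route at 17.

Further compounds
F1 | step 7 | (1R,6S)-3-(4-bromo-2-hydroxypent-4-en-1-yl)-4,7,7-trimethylbicyclo[4.1.0]hept-3-en-2-one, both carbinol epimers | CC1(C)[C@H]2CC(C)=C(CC(O)CC(Br)=C)C(=O)[C@@H]12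
F2 | step 7 | (1R,6S)-3-(4-bromo-2-oxopent-4-en-1-yl)-4,7,7-trimethylbicyclo[4.1.0]hept-3-en-2-one | CC1(C)[C@H]2CC(C)=C(CC(=O)CC(Br)=C)C(=O)[C@@H]12
F3 | step 7 | 15-nor-4-methylene-8,11-cycloeremophilane-2,9-dione (exocyclic C4=CH2, 5β-methyl) | CC1(C)[C@H]2C[C@@]3(C)C(CC(=O)CC3=C)C(=O)[C@@H]12
F4 | step 10 | 11-bromo-10βH-eremophilane-2,9-dione | CC(C)(Br)[C@H]1C[C@@]2(C)[C@H](CC(=O)C[C@@H]2C)C(=O)C1
F5 | step 10 | 10βH-eremophil-11-ene-2,9-dione | C=C(C)[C@H]1C[C@@]2(C)[C@H](CC(=O)C[C@@H]2C)C(=O)C1
F6 | step 10 | 2,2-ethylenedioxy-10βH-eremophil-11-en-9-one | C=C(C)[C@H]1C[C@@]2(C)[C@H](CC3(OCCO3)C[C@@H]2C)C(=O)C1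
F7 | step 12 | 8β-hydroxy-2,2-ethylenedioxy-10βH-eremophil-11-en-9-one | C=C(C)[C@H]1C[C@@]2(C)[C@H](CC3(OCCO3)C[C@@H]2C)C(=O)[C@H]1O
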